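**Retrosynthetic overview**
1. Target ⇐ two late acylations; the oxonane (ten-membered carbocycle) is closed last at C6–C7 by CrCl2/NiCl2 alkenyl–aldehyde addition.
2. ε-Lactone ⇐ acylation of the C3 oxygen by the C16 acid; tetrahydrofuran ⇐ opening of the (2R,3S)-epoxide of the Z-C2=C3 olefin by the C9 hydroxyl (5-exo, inversion at C2).
3. Cyclohexane ⇐ C1–C10 bond (the cembranoid C2–C11 closure) by allyl cation–olefin cyclization of an open-chain Z-neryl carbamate; the carbamate traps the C11 cation, and C1, C10 and C11 follow from C14.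
4. Cyclization substrate ⇐ nerol-derived allylboron (C9–C17, C20) + butenolide lactol (C1–C6, C18) joined at C1–C14; C7, C8 and C19 come from 2,3-dibromopropene.
5. Ring order: cyclohexane → tetrahydrofuran → ε-lactone → oxonane.

Assumption 1: locants C1–C20 are the eunicellane locants of the target (C1/C10 ring fusion, C2–O–C9 ether, C16 lactone carbonyl).
Assumption 2: for each chiral ligand, auxiliary or catalyst, the enantiomer written is taken to be the one that gives the drawn configuration.
Assumption 3: O–metal and O–boron alkoxides that are only hydrolysed at work-up are not numbered as intermediates.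

**Step 1**
Reactants: 1 nerol + 2 N,N-dimethylcarbamoyl chloride
Product: 3 neryl N,N-dimethylcarbamate
Conditions: NaH, THF, 0 °C to rt
Reagents that add atoms: none
Why: O-carbamoylation of the alkoxide (acyl substitution) installs the group that later traps the C11 cation; no stereocentre is formed.

**Step 2**
Reactants: 3 neryl N,N-dimethylcarbamate
Product: 4 C16 allylic alcohol
Conditions: SeO2 (10 mol %), t-BuOOH, salicylic acid (cat.), CH2Cl2, rt, stopped at partial conversion
Reagents that add atoms: tert-butyl hydroperoxide, CC(C)(C)OO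
Why: SeO2 allylic oxidation (ene/[2,3]-sigmatropic sequence) is selective for the E-methyl group of the terminal olefin because the 2,3-olefin is deactivated by the allylic carbamate.

**Step 3**
Reactants: 4 C16 allylic alcohol
Product: 5 allylboronic acid
Conditions: B2(OH)4, Pd(MeCN)4(BF4)2 (5 mol %), DMSO/MeOH, rt, argon
Reagents that add atoms: tetrahydroxydiboron, OB(O)B(O)O
Why: Pd-catalysed borylation of a free allylic alcohol (Szabó type) gives the linear E allylboronic acid by borylation of the allylpalladium intermediate at its less hindered terminus, the poorer carbamate leaving group staying intact.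

**Step 4**
Reactants: 6 3-[(tert-butyldimethylsilyl)oxy]propanal + 7 methyl propiolate
Product: 8 propargylic alcohol
Conditions: Me2Zn, (S,S)-2,6-bis{[2-(hydroxydiphenylmethyl)pyrrolidin-1-yl]methyl}-4-methylphenol (20 mol %), toluene, 4 °C; aq. NH4Cl
Reagents that add atoms: none
Why: Zn–ProPhenol catalysed enantioselective alkynylation of the aldehyde (Trost alkynylation) sets C4 as R by ligand control.

**Step 5**
Reactants: 8 propargylic alcohol
Product: 10 silyl butenolide, via hydroxy enoate 9 (not isolated)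
Conditions: MeLi, CuI, THF, −78 °C; aq. NH4Cl; silica gel
Reagents that add atoms: lithium dimethylcuprate (Me2CuLi), [Li+].C[Cu-]C
Why: syn-carbocupration (conjugate addition) puts the methyl group on C3 cis to H2, so the Z-γ-hydroxy enoate lactonizes and the ring locks the C2=C3 geometry as Z; C4 is untouched.

**Step 6**
Reactants: 10 silyl butenolide
Product: 11 lactol
Conditions: i-Bu2AlH (1.1 equiv), CH2Cl2, −78 °C; Rochelle salt, kept neutral and cold
Reagents that add atoms: none
Why: half-reduction of the lactone stops at the aluminium hemiacetal and gives the lactol, a masked Z-γ-hydroxy enal, which is not exposed to acid so that it does not dehydrate to a furan.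

**Step 7**
Reactants: 5 allylboronic acid + 11 lactol
Product: 13 open-chain ene-diol, via tartrate boronate 12 (not isolated)
Conditions: diisopropyl (R,R)-tartrate, 4 Å sieves, toluene, rt; then 11, −78 °C; aq. NaHCO3
Reagents that add atoms: none
Why: Roush tartrate allylboration of the open hydroxy-enal form through a closed chair transition state gives the 1,14-anti product from the E boronate, and the tartrate sets C14 as S (C1 as R) independently of the remote C4 centre.

**Step 8**
Reactants: 13 open-chain ene-diol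
Product: 16 cyclic carbonate, via dihydrofuran 14 (not isolated), via iminium carbonate 15 (not isolated)
Conditions: BF3·OEt2 (2.2 equiv), CH2Cl2, −78 to −40 °C; aq. NaHCO3, rt
Reagents that add atoms: water, O
Why: Proposed new method: BF3 dehydrates the Z-ene-1,4-diol to the 2,5-dihydrofuran, whose allylic C1–O bond ionises reversibly to a Z-locked allyl cation (tertiary C3 terminus, C4–O–BF3 counter-ion); the Z-neryl olefin attacks C1 through a chair transition state with the C14 isopropenyl and C1 alkenyl groups equatorial and C9 necessarily axial, and the carbamate carbonyl captures the C11 cation anti to the new bond, so C1 (S), C10 (R) and C11 (R) all follow from C14 and hydrolysis of the iminium gives the carbonate; the closest known reactions are allylic-alcohol-initiated (Johnson-type) cation–olefin cyclizations, carbonate- or carbamate-terminated polyene cyclizations and Ferrier-type ionisation of cyclic allylic ethers.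

**Step 9**
Reactants: 16 cyclic carbonate
Product: 17 triol
Conditions: K2CO3 (0.2 equiv), MeOH, rt
Reagents that add atoms: none
Why: base-catalysed transesterification of the cyclic carbonate frees the C9 primary and C11 tertiary alcohols without touching the silyl ether or any stereocentre.

**Step 10**
Reactants: 17 triol
Product: 18 hydroxy aldehyde
Conditions: 2,2,6,6-tetramethylpiperidin-1-oxyl (10 mol %), PhI(OAc)2 (1.1 equiv), CH2Cl2, 0 °C to rt
Reagents that add atoms: none
Why: oxoammonium oxidation is selective for the unhindered primary alcohol over the hindered secondary allylic and tertiary alcohols, and the neutral conditions avoid retro-aldol cleavage and epimerisation at C10.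

**Step 11**
Reactants: 19 2,3-dibromopropene
Product: 21 2-bromoallyl pinacol boronate, via allylzinc bromide 20 (not isolated)
Conditions: Zn dust, THF, 0 °C; then 2-isopropoxy-4,4,5,5-tetramethyl-1,3,2-dioxaborolane, −78 °C to rt; aq. NH4Cl
Reagents that add atoms: 2-isopropoxy-4,4,5,5-tetramethyl-1,3,2-dioxaborolane, CC(C)OB1OC(C)(C)C(C)(C)O1
Why: zinc inserts only into the allylic C–Br bond and zinc-to-boron exchange (Barbier-type borylation) gives the allylboronate with the vinylic bromide intact.

**Step 12**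
Reactants: 18 hydroxy aldehyde + 21 2-bromoallyl pinacol boronate
Product: 22 bromoallyl carbinol
Conditions: (S)-3,3′-bis(2,4,6-triisopropylphenyl)-1,1′-binaphthyl-2,2′-diyl hydrogen phosphate (10 mol %), 4 Å sieves, toluene, −30 °C; aq. NaHCO3
Reagents that add atoms: none
Why: chiral phosphoric acid catalysed allylboration (Antilla type) proceeds through a closed, non-chelated chair transition state, and catalyst control reinforces the Felkin–Anh preference (C11 as the large group) to give the 9S alcohol.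

**Step 13**
Reactants: 22 bromoallyl carbinol
Product: 24 tetrahydrofuran triol, via epoxy alcohol 23 (not isolated)
Conditions: VO(acac)2 (5 mol %), t-BuOOH, CH2Cl2, 0 °C; then pyridinium p-toluenesulfonate (cat.), rt
Reagents that add atoms: tert-butyl hydroperoxide, CC(C)(C)OO
Why: hydroxyl-directed VO(acac)2 epoxidation of the Z-allylic alcohol in its A(1,3)-minimised conformer delivers oxygen syn to the C4 hydroxyl (2R,3S), and the C9 hydroxyl then opens the epoxide at C2 in a 5-exo SN2 process with inversion (2S), leaving the C3 oxygen in its final configuration (Kishi-type epoxidation–cyclization).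

**Step 14**
Reactants: 24 tetrahydrofuran triol
Product: 25 C4 octanoate
Conditions: octanoyl chloride (1.2 equiv), pyridine, 4-(dimethylamino)pyridine (cat.), CH2Cl2, 0 °C
Reagents that add atoms: octanoyl chloride, CCCCCCCC(Cl)=O
Why: acylation occurs only at the secondary C4 hydroxyl because the C3 and C11 hydroxyls are tertiary.

**Step 15**
Reactants: 25 C4 octanoate
Product: 27 C16 alcohol, via alkylborane 26 (not isolated)
Conditions: 9-borabicyclo[3.3.1]nonane (3 equiv), THF, 0 °C to rt; then 30% H2O2, aq. NaHCO3, 0 °C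
Reagents that add atoms: hydrogen peroxide, OO
Why: hydroboration–oxidation with the bulky borane is selective for the isopropenyl group over the bromo-olefin, and attack anti to the larger C1 substituent in the conformer with H14 eclipsing the olefin sets C15 as R (acyclic 1,2-induction).

**Step 16**
Reactants: 27 C16 alcohol
Product: 28 C16 acid
Conditions: 2,2,6,6-tetramethylpiperidin-1-oxyl (20 mol %), PhI(OAc)2 (2.5 equiv), MeCN/H2O 1:1, rt
Reagents that add atoms: water, O
Why: oxoammonium oxidation takes the only primary alcohol through the aldehyde hydrate to the acid under near-neutral conditions that do not epimerise C15.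

**Step 17**
Reactants: 28 C16 acid
Product: 30 bromo lactone, via mixed anhydride 29 (not isolated)
Conditions: 2,4,6-trichlorobenzoyl chloride, Et3N, THF, rt; then 4-(dimethylamino)pyridine, toluene, 80 °C
Reagents that add atoms: none
Why: Yamaguchi lactonization acylates the C3 tertiary alcohol intramolecularly because the C15 side chain and the C3 oxygen lie on the same face of the rigid bicycle, while the C11 hydroxyl is trans to the side chain and cannot reach.

**Step 18**
Reactants: 30 bromo lactone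
Product: 31 C6 alcohol
Conditions: HF·pyridine, THF/pyridine, 0 °C to rt
Reagents that add atoms: none
Why: fluoride-mediated desilylation removes the primary silyl ether without affecting the esters, the lactone or the bromo-olefin.

**Step 19**
Reactants: 31 C6 alcohol
Product: 32 C6 aldehyde
Conditions: Dess–Martin periodinane, NaHCO3, CH2Cl2, 0 °C to rt
Reagents that add atoms: none
Why: buffered Dess–Martin oxidation gives the β-acyloxy aldehyde without β-elimination.

**Step 20**
Reactants: 32 C6 aldehyde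
Product: 34 C6 allylic alcohol, via alkenylchromium 33 (not isolated)
Conditions: CrCl2 (10 equiv), NiCl2 (1 mol % of Cr), DMSO, rt, 0.003 M
Reagents that add atoms: none
Why: Nozaki–Hiyama–Kishi reaction, in which NiCl2-mediated activation of the C–Br bond and transmetalation to chromium give an alkenylchromium species that adds intramolecularly to the aldehyde, closing the oxonane; attack on the exposed aldehyde face of the templated tricycle is expected to give the 6R alcohol, as in closely related oxonane closures.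

**Step 21**
Reactants: 34 C6 allylic alcohol
Product: 35 target
Conditions: butyric anhydride, 4-(dimethylamino)pyridine, pyridine, CH2Cl2, rt
Reagents that add atoms: butyric anhydride, CCCC(=O)OC(=O)CCC
Why: acylation of the only secondary hydroxyl, the tertiary C11 hydroxyl being unreactive, gives the target.

**Compound list**
1 | nerol, (2Z)-3,7-dimethylocta-2,6-dien-1-ol | CC(C)=CCC/C(C)=C\CO | starting material
2 | N,N-dimethylcarbamoyl chloride | CN(C)C(Cl)=O | starting material
3 | neryl N,N-dimethylcarbamate | CN(C)C(=O)OC/C=C(/C)CCC=C(C)C | intermediate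
4 | (2Z,6E)-8-hydroxy-3,7-dimethylocta-2,6-dien-1-yl dimethylcarbamate | CN(C)C(=O)OC/C=C(/C)CC/C=C(\C)CO | intermediate
5 | [(2E,6Z)-8-(dimethylcarbamoyloxy)-2,6-dimethylocta-2,6-dien-1-yl]boronic acid | CN(C)C(=O)OC/C=C(/C)CC/C=C(\C)CB(O)O | intermediate
6 | 3-[(tert-butyldimethylsilyl)oxy]propanal | O=CCCO[Si](C)(C)C(C)(C)C | starting material
7 | methyl propiolate | C#CC(=O)OC | starting material
8 | methyl (4R)-6-[(tert-butyldimethylsilyl)oxy]-4-hydroxyhex-2-ynoate | COC(=O)C#C[C@H](O)CCO[Si](C)(C)C(C)(C)C | intermediate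
9 | methyl (2Z,4R)-6-[(tert-butyldimethylsilyl)oxy]-4-hydroxy-3-methylhex-2-enoate | COC(=O)/C=C(/C)[C@H](O)CCO[Si](C)(C)C(C)(C)C | intermediate (not isolated)
10 | (5R)-5-{2-[(tert-butyldimethylsilyl)oxy]ethyl}-4-methylfuran-2(5H)-one | CC1=CC(=O)O[C@@H]1CCO[Si](C)(C)C(C)(C)C | intermediate
11 | (5R)-5-{2-[(tert-butyldimethylsilyl)oxy]ethyl}-4-methyl-2,5-dihydrofuran-2-ol, both C2 epimers (furan C2 = target C1) | CC1=CC(O)O[C@@H]1CCO[Si](C)(C)C(C)(C)C | intermediate
12 | diisopropyl (4R,5R)-2-[(2E,6Z)-8-(dimethylcarbamoyloxy)-2,6-dimethylocta-2,6-dien-1-yl]-1,3,2-dioxaborolane-4,5-dicarboxylate | CN(C)C(=O)OC/C=C(/C)CC/C=C(\C)CB1O[C@@H](C(=O)OC(C)C)[C@H](C(=O)OC(C)C)O1 | intermediate (not isolated)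
13 | (2Z,6S,7R,8Z,10R)-12-[(tert-butyldimethylsilyl)oxy]-7,10-dihydroxy-3,9-dimethyl-6-(prop-1-en-2-yl)dodeca-2,8-dien-1-yl dimethylcarbamate (target locants 1R,4R,14S) | CN(C)C(=O)OC/C=C(/C)CC[C@@H](C(C)=C)[C@H](O)/C=C(/C)[C@H](O)CCO[Si](C)(C)C(C)(C)C | intermediate
14 | 2,5-dihydrofuran from 13 with O bridging C1 and C4 (4R,14S; C1 epimers), neryl carbamate and isopropenyl unchanged | CN(C)C(=O)OC/C=C(/C)CC[C@@H](C(C)=C)C1C=C(C)[C@@H](CCO[Si](C)(C)C(C)(C)C)O1 | intermediate (not isolated)
15 | zwitterion: 2-(dimethyliminio)-1,3-dioxane cis-fused at C10–C11 of the new cyclohexane, C4–O–BF3 (1S,4R,10R,11R,14R) | CC(=C)[C@@H]1CC[C@@]2(C)OC(=[N+](C)C)OC[C@H]2[C@H]1/C=C(/C)[C@H](O[B-](F)(F)F)CCO[Si](C)(C)C(C)(C)C | intermediate (not isolated)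
16 | cyclic carbonate (1S,4R,10R,11R,14R): cyclohexane C1/C10/C11/C12/C13/C14 with the C9–O–C(=O)–O–C11 carbonate cis-fused, C11 methyl, C14 isopropenyl trans to the C1 chain, C1 bearing (Z)-CH=C(CH3)–CH(OH)–CH2CH2OTBS cis to C9 | CC(=C)[C@@H]1CC[C@@]2(C)OC(=O)OC[C@H]2[C@H]1/C=C(/C)[C@H](O)CCO[Si](C)(C)C(C)(C)C | intermediate
17 | triol (1S,4R,10R,11R,14R): as 16 with free C9 CH2OH and C11 OH | CC(=C)[C@@H]1CC[C@@](C)(O)[C@@H](CO)[C@H]1/C=C(/C)[C@H](O)CCO[Si](C)(C)C(C)(C)C | intermediate
18 | hydroxy aldehyde (1S,4R,10S,11R,14R): as 17 with C9 as CHO | CC(=C)[C@@H]1CC[C@@](C)(O)[C@@H](C=O)[C@H]1/C=C(/C)[C@H](O)CCO[Si](C)(C)C(C)(C)C | intermediate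
19 | 2,3-dibromopropene | C=C(Br)CBr | starting material
20 | (2-bromoprop-2-en-1-yl)zinc bromide | C=C(Br)C[Zn]Br | intermediate (not isolated)
21 | 2-(2-bromoprop-2-en-1-yl)-4,4,5,5-tetramethyl-1,3,2-dioxaborolane | C=C(Br)CB1OC(C)(C)C(C)(C)O1 | intermediate
22 | bromoallyl carbinol (1S,4R,9S,10R,11R,14R): as 18 with C9 as CH(OH)–CH2–C(Br)=CH2 | CC(=C)[C@@H]1CC[C@@](C)(O)[C@@H]([C@@H](O)CC(Br)=C)[C@H]1/C=C(/C)[C@H](O)CCO[Si](C)(C)C(C)(C)C | intermediate
23 | (2R,3S)-2,3-epoxide of 22, epoxide oxygen syn to the C4 hydroxyl | CC(=C)[C@@H]1CC[C@@](C)(O)[C@@H]([C@@H](O)CC(Br)=C)[C@H]1[C@H]2O[C@@]2(C)[C@H](O)CCO[Si](C)(C)C(C)(C)C | intermediate (not isolated)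
24 | tetrahydrofuran triol (1S,2S,3S,4R,9S,10R,11R,14R): cis-fused hydroisobenzofuran with C2–O–C9 ether, free C3, C4 and C11 hydroxyls, 2-bromoallyl on C9, isopropenyl on C14, CH2CH2OTBS on C4 | CC(=C)[C@@H]1CC[C@@](C)(O)[C@H]2[C@H](CC(Br)=C)O[C@@H]([C@@H]12)[C@@](C)(O)[C@H](O)CCO[Si](C)(C)C(C)(C)C | intermediate
25 | C4 octanoate of 24 | CC(=C)[C@@H]1CC[C@@](C)(O)[C@H]2[C@H](CC(Br)=C)O[C@@H]([C@@H]12)[C@@](C)(O)[C@H](OC(=O)CCCCCCC)CCO[Si](C)(C)C(C)(C)C | intermediate
26 | B-alkyl-9-borabicyclo[3.3.1]nonane from 25, boron on C16, C15 configured as in the target | C[C@@H](CB1C2CCCC1CCC2)[C@@H]1CC[C@@](C)(O)[C@H]2[C@H](CC(Br)=C)O[C@@H]([C@@H]12)[C@@](C)(O)[C@H](OC(=O)CCCCCCC)CCO[Si](C)(C)C(C)(C)C | intermediate (not isolated)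
27 | C16 primary alcohol (15R), otherwise as 25 | C[C@@H](CO)[C@@H]1CC[C@@](C)(O)[C@H]2[C@H](CC(Br)=C)O[C@@H]([C@@H]12)[C@@](C)(O)[C@H](OC(=O)CCCCCCC)CCO[Si](C)(C)C(C)(C)C | intermediate
28 | C16 carboxylic acid (15R), otherwise as 25 | C[C@@H](C(=O)O)[C@@H]1CC[C@@](C)(O)[C@H]2[C@H](CC(Br)=C)O[C@@H]([C@@H]12)[C@@](C)(O)[C@H](OC(=O)CCCCCCC)CCO[Si](C)(C)C(C)(C)C | intermediate
29 | mixed anhydride of 28 with 2,4,6-trichlorobenzoic acid | C[C@@H](C(=O)OC(=O)c1c(Cl)cc(Cl)cc1Cl)[C@@H]1CC[C@@](C)(O)[C@H]2[C@H](CC(Br)=C)O[C@@H]([C@@H]12)[C@@](C)(O)[C@H](OC(=O)CCCCCCC)CCO[Si](C)(C)C(C)(C)C | intermediate (not isolated)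
30 | bromo lactone (1S,2S,3S,4R,9S,10R,11R,14R,15R): tricyclic C16(=O)–O–C3 ε-lactone, C4 octanoate, C9 2-bromoallyl, C6 OTBS | C=C(Br)C[C@@H]2O[C@H]3[C@H]4[C@@H](CC[C@@](C)(O)[C@H]42)[C@@H](C)C(=O)O[C@@]3(C)[C@H](OC(=O)CCCCCCC)CCO[Si](C)(C)C(C)(C)C | intermediate
31 | C6 primary alcohol of 30 | C=C(Br)C[C@@H]2O[C@H]3[C@H]4[C@@H](CC[C@@](C)(O)[C@H]42)[C@@H](C)C(=O)O[C@@]3(C)[C@H](OC(=O)CCCCCCC)CCO | intermediate
32 | C6 aldehyde of 30 | C=C(Br)C[C@@H]2O[C@H]3[C@H]4[C@@H](CC[C@@](C)(O)[C@H]42)[C@@H](C)C(=O)O[C@@]3(C)[C@H](OC(=O)CCCCCCC)CC=O | intermediate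
33 | C7 alkenylchromium dichloride of 32 | C=C([Cr](Cl)Cl)C[C@@H]2O[C@H]3[C@H]4[C@@H](CC[C@@](C)(O)[C@H]42)[C@@H](C)C(=O)O[C@@]3(C)[C@H](OC(=O)CCCCCCC)CC=O | intermediate (not isolated)
34 | 6-O-debutanoyl derivative of the target (6R allylic alcohol, 7(19)-exo-methylene) | C=C1C[C@@H]2O[C@H]3[C@H]4[C@@H](CC[C@@](C)(O)[C@H]42)[C@@H](C)C(=O)O[C@@]3(C)[C@H](OC(=O)CCCCCCC)C[C@H]1O | intermediate
35 | target (1S,2S,3S,4R,6R,9S,10R,11R,14R,15R) | C=C1C[C@@H]2O[C@H]3[C@H]4[C@@H](CC[C@@](C)(O)[C@H]42)[C@@H](C)C(=O)O[C@@]3(C)[C@H](OC(=O)CCCCCCC)C[C@H]1OC(=O)CCC | target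

**Totals**
Total step count: 21 (steps 1–3 and 4–6 are two convergent arms; step 11 prepares the bromoallyl boronate).
Longest linear sequence: 17 steps (1–3, 7–10, 12–21; the arm from 6 through steps 4–6 is equally long).

**Three steps most likely to fail, with fallbacks**

Step 8 is unprecedented as a whole; the risks are elimination of the allyl cation, loss of the Z geometry, or simple re-closure of the dihydrofuran. The fallback sets out from 13 and comes back at 16, replacing the reversible Lewis-acid ring opening by an irreversible solvolysis. 13 is treated with 1,1′-sulfonyldiimidazole and NaH (THF, −20 °C) to give the seven-membered, Z-locked cyclic sulfate F5. Warming F5 in 1,1,1,3,3,3-hexafluoropropan-2-ol with 2,6-di-tert-butylpyridine ionises the allylic C1–O bond, and the tethered sulfate monoanion cannot re-close onto the cation. The same chair cyclization and carbamate capture follow, and aqueous work-up gives the sulfate monoester F6. Catalytic H2SO4 in wet THF hydrolyses F6 to 16.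

Step 7 may fail because the lactol reacts only through its minor open form and can dehydrate to a furan, and because tartrate control over a conjugated aldehyde may be modest. The fallback sets out from 10 and comes back at 13, using an open-chain, O-protected Z-enal instead of the lactol. Excess i-Bu2AlH reduces 10 to the Z-diol F1. Et3SiCl and imidazole give the bis(triethylsilyl) ether F2. Swern conditions (oxalyl chloride, DMSO, Et3N) cleave and oxidise only the primary allylic silyl ether to the Z-enal F3. Allylboration of F3 with tartrate boronate 12 gives the mono-protected diol F4. Pyridinium p-toluenesulfonate in MeOH removes the triethylsilyl group to give 13.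

Step 20 is a medium-ring closure on a rigid, lactone-bearing tricycle and may give oligomers or the wrong C6 epimer. The fallback sets out from 31 and comes back at 34, replacing the chromium-mediated alkenyl halide addition by a nickel-catalysed reductive alkyne–aldehyde macrocyclization. Bu4NF in DMF eliminates HBr from 31 to give the terminal alkyne F7. Dess–Martin oxidation gives the alkynyl aldehyde F8. Ni(cod)2 with 1,3-bis(2,6-diisopropylphenyl)imidazol-2-ylidene and Et3SiH (toluene, high dilution) couples the internal alkyne carbon to the aldehyde to give the exo-methylene macrocyclic silyl ether F9. HF·pyridine then gives 34.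

**Further compounds**
F1 | step 7 | (2Z,4R)-6-[(tert-butyldimethylsilyl)oxy]-3-methylhex-2-ene-1,4-diol | OC/C=C(/C)[C@H](O)CCO[Si](C)(C)C(C)(C)C
F2 | step 7 | 1,4-bis(triethylsilyl) ether of F1 | CC[Si](CC)(CC)OC/C=C(/C)[C@H](O[Si](CC)(CC)CC)CCO[Si](C)(C)C(C)(C)C
F3 | step 7 | (2Z,4R)-6-[(tert-butyldimethylsilyl)oxy]-3-methyl-4-[(triethylsilyl)oxy]hex-2-enal | O=C/C=C(/C)[C@H](O[Si](CC)(CC)CC)CCO[Si](C)(C)C(C)(C)C
F4 | step 7 | 4-O-triethylsilyl ether of 13 | CN(C)C(=O)OC/C=C(/C)CC[C@@H](C(C)=C)[C@H](O)/C=C(/C)[C@H](O[Si](CC)(CC)CC)CCO[Si](C)(C)C(C)(C)C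
F5 | step 8 | seven-membered cyclic sulfate of the C1/C4 diol of 13 | CN(C)C(=O)OC/C=C(/C)CC[C@@H](C(C)=C)[C@@H]1OS(=O)(=O)O[C@H](CCO[Si](C)(C)C(C)(C)C)C(C)=C1
F6 | step 8 | C4 hydrogen sulfate of 16 | CC(=C)[C@@H]1CC[C@@]2(C)OC(=O)OC[C@H]2[C@H]1/C=C(/C)[C@H](OS(=O)(=O)O)CCO[Si](C)(C)C(C)(C)C
F7 | step 20 | C7 terminal alkyne analogue of 31 (propargyl on C9) | C#CC[C@@H]2O[C@H]3[C@H]4[C@@H](CC[C@@](C)(O)[C@H]42)[C@@H](C)C(=O)O[C@@]3(C)[C@H](OC(=O)CCCCCCC)CCO
F8 | step 20 | C6 aldehyde of F7 | C#CC[C@@H]2O[C@H]3[C@H]4[C@@H](CC[C@@](C)(O)[C@H]42)[C@@H](C)C(=O)O[C@@]3(C)[C@H](OC(=O)CCCCCCC)CC=O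
F9 | step 20 | 6-O-triethylsilyl ether of 34 | C=C1C[C@@H]2O[C@H]3[C@H]4[C@@H](CC[C@@](C)(O)[C@H]42)[C@@H](C)C(=O)O[C@@]3(C)[C@H](OC(=O)CCCCCCC)C[C@H]1O[Si](CC)(CC)CC
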